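**Assumption:** The target SMILES has no stereocentre, and its diaryl ether axis rotates freely at room temperature. The compound is therefore achiral and "single enantiomer" needs no stereocontrol. Compounds 1 and 7 are taken as catalogue chemicals.

## Retrosynthetic overview
1. Cut the ring A carbon–oxygen bond of the diaryl ether in 9. This gives 2,4-dibromophenol 7 and the tribromo o-quinone diazide 6, joined by a new Rh carbene O–H insertion. The carbonyl O of 6 becomes the free central OH.
2. 6 comes from diazotisation of 2-amino-3,4,5-tribromo-6-methoxyphenol 4.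
3. 4 comes from N-acetylation, exhaustive bromination and deacetylation of 2-amino-6-methoxyphenol 1. All three free positions are ortho or para to a donor group.
4. No ring is formed. Both benzene rings are bought, and each carries all its bromines before the union, so there is no late bromination choice.

## Route

Step 1
Reactants: 1 2-amino-6-methoxyphenol
Product: 2 N-(2-hydroxy-3-methoxyphenyl)acetamide
Conditions: Ac2O (1.05 equiv), EtOAc, 0 °C to rt
Reagents that add atoms: acetic anhydride, CC(=O)OC(C)=O
Why: Chemoselective N-acetylation (nucleophilic acyl substitution) works because the amine is far more nucleophilic than the hydrogen-bonded phenol, the amide protects the aminophenol from oxidation by bromine, and no stereocentre is formed.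

Step 2
Reactants: 2 N-(2-hydroxy-3-methoxyphenyl)acetamide
Product: 3 N-(2,3,4-tribromo-6-hydroxy-5-methoxyphenyl)acetamide
Conditions: Br2 (3.3 equiv), AcOH, rt to 50 °C; aq NaHSO3 quench
Reagents that add atoms: bromine, BrBr
Why: In this exhaustive electrophilic aromatic bromination each of the only three free positions is ortho or para to OH, OMe or NHAc, so a single tribromide can form and no stereocentre is formed.

Step 3
Reactants: 3 N-(2,3,4-tribromo-6-hydroxy-5-methoxyphenyl)acetamide
Product: 4 2-amino-3,4,5-tribromo-6-methoxyphenol
Conditions: 6 M aq HCl/1,4-dioxane (1:1), reflux, 16 h; then H2O, filter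
Reagents that add atoms: none
Why: Acid-catalysed amide hydrolysis is assisted by the neighbouring OH (N-to-O acyl shift), aryl bromides and the methyl ether are inert to aqueous HCl, and the very weakly basic amine separates as the free base on dilution.

Step 4
Reactants: 4 2-amino-3,4,5-tribromo-6-methoxyphenol
Product: 6 3,4,5-tribromo-6-diazo-2-methoxycyclohexa-2,4-dien-1-one, via diazonium tetrafluoroborate 5 (not isolated)
Conditions: t-BuONO (1.3 equiv), 48% aq HBF4 (1.5 equiv), MeCN, 0 °C; then aq NaOAc, 0 °C, dark; filter, dry in vacuo
Reagents that add atoms: tert-butyl nitrite, CC(C)(C)ON=O; tetrafluoroboric acid, [H+].F[B-](F)(F)F (stays only in the not isolated salt 5)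
Why: Diazotisation with an alkyl nitrite suits weakly basic anilines, and acetate then removes the very acidic ortho-OH proton (classical o-quinone diazide formation) to give a neutral, water-insoluble diazo-oxide that the three bromines stabilise.

Step 5
Reactants: 6 3,4,5-tribromo-6-diazo-2-methoxycyclohexa-2,4-dien-1-one; 7 2,4-dibromophenol (2.0 equiv)
Product: 9 3,4,5-tribromo-2-(2,4-dibromophenoxy)-6-methoxyphenol, via rhodium quinoid carbene 8 (not isolated)
Conditions: Rh2(esp)2 (1 mol %), 4 Å MS, ClCH2CH2Cl, 60 °C, dark, 6 added by syringe pump over 4 h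
Reagents that add atoms: none
Why: Proposed new method: this is an aromatising carbene O–H insertion used as a diaryl ether synthesis, in which Rh2(esp)2 binds the diazo carbon of 6, N2 leaves, the oxygen of 7 attacks the electrophilic carbene carbon of 8, and a proton shift from the oxonium ylide to the former carbonyl oxygen restores the benzene ring, so the new ArO–C bond must lie ortho to the freed OH; the medium is neutral and Rh(II) leaves all five C–Br bonds untouched, 7 has a blocked para position and a deactivated ring (no C–H arylation), 9 is more hindered and less nucleophilic than 7 (no second insertion), 60 °C in the dark lies below the Wolff ring-contraction threshold, and no stereocentre is formed; the closest known reaction types are Rh(II)-catalysed O–H insertion of diazonaphthoquinones into aliphatic alcohols and of α-diazocarbonyl compounds into phenols, neither shown for a monocyclic perhalogenated o-quinone diazide nor for a phenol partner giving a diaryl ether.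

## Compound list
No compound carries a stereocentre.

1 | 2-amino-6-methoxyphenol | COc1cccc(N)c1O | starting material
2 | N-(2-hydroxy-3-methoxyphenyl)acetamide | COc1cccc(NC(C)=O)c1O | intermediate
3 | N-(2,3,4-tribromo-6-hydroxy-5-methoxyphenyl)acetamide | COc1c(Br)c(Br)c(Br)c(NC(C)=O)c1O | intermediate
4 | 2-amino-3,4,5-tribromo-6-methoxyphenol | COc1c(Br)c(Br)c(Br)c(N)c1O | intermediate
5 | 2,3,4-tribromo-6-hydroxy-5-methoxybenzenediazonium tetrafluoroborate (not isolated) | COc1c(Br)c(Br)c(Br)c([N+]#N)c1O.F[B-](F)(F)F | intermediate
6 | 3,4,5-tribromo-6-diazo-2-methoxycyclohexa-2,4-dien-1-one | COC1=C(Br)C(Br)=C(Br)C(=[N+]=[N-])C1=O | intermediate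
7 | 2,4-dibromophenol | Oc1ccc(Br)cc1Br | starting material
8 | rhodium quinoid carbene of 6, Rh2(esp)2 core written as [Rh] (not isolated) | COC1=C(Br)C(Br)=C(Br)C(=[Rh])C1=O | intermediate
9 | 3,4,5-tribromo-2-(2,4-dibromophenoxy)-6-methoxyphenol | COc1c(O)c(Oc2ccc(Br)cc2Br)c(Br)c(Br)c1Br | target

## Step count
- **Total step count:** 5
- **Longest linear sequence:** 5 (1 → 2 → 3 → 4 → 6 → 9)

## The three steps most likely to fail

**Step 5 (proposed new step).** The risks are slow N2 loss at the hindered, electron-poor diazo carbon, Wolff ring contraction, and azine or oligomer formation. The fallback uses only known chemistry, sets out from 7 and comes back to the route at 9. Compound 7 and purchased 2-fluoro-6-methoxybenzaldehyde F1 are joined by SNAr (K2CO3, DMF, 110 °C; the ortho formyl group activates the fluoride) to give 2-(2,4-dibromophenoxy)-6-methoxybenzaldehyde F2. Baeyer–Villiger oxidation (mCPBA, CH2Cl2, rt) gives 2-(2,4-dibromophenoxy)-6-methoxyphenyl formate F3. Methanolysis (cat. K2CO3, MeOH, rt) gives 2-(2,4-dibromophenoxy)-6-methoxyphenol F4. Br2 (3.1 equiv, AcOH, rt to 40 °C) then fills the three free positions of the phenol ring and gives 9, because the doubly brominated second ring is too deactivated to react.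

**Step 3.** The risk is that the acetanilide, flanked by OH and Br, hydrolyses too slowly, or that long heating in acid causes partial loss of bromine. The fallback replaces the amide with one that is cleaved by mild base. It sets out from 1 and comes back at 4. Compound 1 with (CF3CO)2O and pyridine (CH2Cl2, 0 °C) gives 2,2,2-trifluoro-N-(2-hydroxy-3-methoxyphenyl)acetamide F5. Br2 (3.3 equiv, AcOH, rt to 50 °C; OH and OMe alone activate all three positions) gives 2,2,2-trifluoro-N-(2,3,4-tribromo-6-hydroxy-5-methoxyphenyl)acetamide F6. K2CO3 in MeOH/H2O (rt, under N2) frees 4.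

**Step 2.** The risk is that the free phenol is oxidised to quinoid products before the third bromine enters. The fallback ties N and O together in one ring so that no oxidisable phenol or anilide is present. It sets out from 1 and comes back at 4. Compound 1 with 1,1'-carbonyldiimidazole (THF, reflux) gives 7-methoxy-1,3-benzoxazol-2(3H)-one F7. Forcing bromination (excess Br2, cat. FeBr3, AcOH, 70 °C; no other ring can compete) gives 4,5,6-tribromo-7-methoxy-1,3-benzoxazol-2(3H)-one F8. Opening the carbamate with aq NaOH/EtOH (reflux, under N2, then AcOH to pH 6) gives 4.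

## Further compounds
F1 | step 5 | 2-fluoro-6-methoxybenzaldehyde (purchased) | COc1cccc(F)c1C=O
F2 | step 5 | 2-(2,4-dibromophenoxy)-6-methoxybenzaldehyde | COc1cccc(Oc2ccc(Br)cc2Br)c1C=O
F3 | step 5 | 2-(2,4-dibromophenoxy)-6-methoxyphenyl formate | COc1cccc(Oc2ccc(Br)cc2Br)c1OC=O
F4 | step 5 | 2-(2,4-dibromophenoxy)-6-methoxyphenol | COc1cccc(Oc2ccc(Br)cc2Br)c1O
F5 | step 3 | 2,2,2-trifluoro-N-(2-hydroxy-3-methoxyphenyl)acetamide | COc1cccc(NC(=O)C(F)(F)F)c1O
F6 | step 3 | 2,2,2-trifluoro-N-(2,3,4-tribromo-6-hydroxy-5-methoxyphenyl)acetamide | COc1c(Br)c(Br)c(Br)c(NC(=O)C(F)(F)F)c1O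
F7 | step 2 | 7-methoxy-1,3-benzoxazol-2(3H)-one | COc1cccc2NC(=O)Oc12
F8 | step 2 | 4,5,6-tribromo-7-methoxy-1,3-benzoxazol-2(3H)-one | COc1c(Br)c(Br)c(Br)c2NC(=O)Oc12
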